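**Plan**

1. Retrosynthesis: both lactone O–C(spiro) bonds are cut first (each 4-bromobutenolide from a 2,3-allenoate), then the allenoates go back to tertiary propargylic carbonates, these to trans-3,4-dibromocyclobutane-1,2-dione plus (S)- and (R)-hex-1-yn-3-ol, and the dione to acetylene plus dichlorovinylene carbonate by cutting both C(spiro)–CHBr ring bonds.
2. Enabling feature: the two spiro carbons (C-5 of each furanone) are adjacent, each carries one ring oxygen and sits next to a CHBr carbon, so the four-membered ring is a masked 3,4-dibromocyclobutane-1,2-dione, i.e. a 1,2-dioxygenated ethylene plus a C2 unit.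
3. Forward order: cyclobutene ring (step 1), ring bromines, dione, two alkynyl carbinols, two exocyclic allenoates, then both butenolide rings in one operation; side-chain acetates last.
4. Relative configuration: Br/Br trans from anti addition of Br2; each acetylide enters anti to the bromine on the neighbouring ring carbon; anti-SN2' carbonylation and axis-to-centre transfer then place each lactone oxygen opposite its carbinol oxygen, i.e. trans to the neighbouring ring bromine and trans to the other lactone oxygen.
5. Each ring bromine lies on the face of the vinylic C–Br carbon (C-4) of the neighbouring lactone, a face that bromide could not reach in a finished bis-spirolactone; hence C–Br is set before C–O.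
6. Absolute configuration: the side chains come from (S)- and (R)-hex-1-yn-3-ol; the configuration of the core is fixed by separating diastereomers after the first alkynylation of the racemic dibromodione.

Key step: step 1

Assumption: 4,5-dichloro-1,3-dioxol-2-one and both enantiomers of hex-1-yn-3-ol are treated as purchasable.

Step 1
Reactants: 1 dichlorovinylene carbonate (4,5-dichloro-1,3-dioxol-2-one); 2 acetylene
Product: 3 cis-1,5-dichloro-2,4-dioxabicyclo[3.2.0]hept-6-en-3-one (meso)
Conditions: hν (Pyrex, >300 nm), acetone (solvent and sensitiser), C2H2 (saturated, continuous stream), −40 °C, run to partial conversion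
Reagents that add atoms: none
Why: Triplet-sensitised [2+2] photocycloaddition: acetone passes triplet energy to 1, whose excited C=C adds to acetylene to give a 1,4-biradical that closes after spin inversion. The closest known reactions are the sensitised [2+2] additions of dichlorovinylene carbonate, vinylene carbonate and maleic anhydride to alkenes and alkynes, the first of these being an established 1,2-dione synthesis. The cyclobutene is closed in two stages, intermolecular C–C bond formation and then radical–radical collapse of the biradical to the four-membered ring, and both bonds between a future spiro carbon and a future CHBr carbon are made here. The two new stereocentres are the chlorinated bridgeheads; they can only be cis because the five-membered carbonate spans them, and they are erased when the dione is unmasked. The step needs cross-addition to win over photodimerisation of 1 and over a second addition to the strained product alkene, which excess acetylene, low temperature and partial conversion should secure; both partners are symmetric, so no regiochemistry arises.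

Step 2
Reactants: 3 cis-1,5-dichloro-2,4-dioxabicyclo[3.2.0]hept-6-en-3-one
Product: 4 trans-6,7-dibromo-cis-1,5-dichloro-2,4-dioxabicyclo[3.2.0]heptan-3-one (racemate)
Conditions: Br2 (1.05 equiv), CH2Cl2, 0 °C, dark
Reagents that add atoms: bromine, BrBr
Why: Electrophilic anti addition of bromine through a bromonium ion should give only the trans-dibromide, as a racemate because the two alkene carbons of meso 3 are enantiotopic.

Step 3
Reactants: 4 trans-6,7-dibromo-cis-1,5-dichloro-2,4-dioxabicyclo[3.2.0]heptan-3-one
Product: 5 rac-(3R,4R)-3,4-dibromocyclobutane-1,2-dione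
Conditions: H2O (5 equiv), acetone, 25 °C; toluene azeotrope; used at once
Reagents that add atoms: none
Why: Hydrolysis of the cyclic carbonate sets free CO2 and a bis(α-chlorohydrin) that loses two HCl to give the 1,2-dione (the dichlorovinylene carbonate dione synthesis); the medium stays acidic, so the CHBr centres should be neither epimerised nor lost by elimination.

Step 4
Reactants: 6 (S)-hex-1-yn-3-ol
Product: 7 (S)-tert-butyl(hex-1-yn-3-yloxy)diphenylsilane
Conditions: TBDPSCl (1.1 equiv), imidazole (2 equiv), DMF, 25 °C
Reagents that add atoms: tert-butyl(chloro)diphenylsilane, CC(C)(C)[Si](Cl)(c1ccccc1)c1ccccc1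
Why: Imidazole-promoted silylation of the secondary alcohol leaves the stereocentre untouched and gives an ether stable to the organometallic steps and to the HBr released in step 9.

Step 5
Reactants: 8 (R)-hex-1-yn-3-ol
Product: 9 (R)-tert-butyl(hex-1-yn-3-yloxy)diphenylsilane
Conditions: TBDPSCl (1.1 equiv), imidazole (2 equiv), DMF, 25 °C
Reagents that add atoms: tert-butyl(chloro)diphenylsilane, CC(C)(C)[Si](Cl)(c1ccccc1)c1ccccc1
Why: Same silylation as in step 4, applied to the enantiomeric alcohol without touching its stereocentre.

Step 6
Reactants: 5 rac-(3R,4R)-3,4-dibromocyclobutane-1,2-dione; 7 (S)-tert-butyl(hex-1-yn-3-yloxy)diphenylsilane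
Product: 13 methyl carbonate of the mono-alkynyl carbinol (carbonate oxygen cis to the neighbouring ring bromine; ring bromines trans; (S) side chain), via lithium acetylide 10 (not isolated), via dichlorocerium acetylide 11 (not isolated), via dichlorocerium alkoxide 12 (not isolated)
Conditions: 7, n-BuLi (1.0 equiv), THF, −78 °C; CeCl3 (anhydrous, 1.1 equiv), −78 °C; 5 (1.0 equiv), −78 °C; ClCO2Me (1.5 equiv), −78 to 0 °C; chromatography on SiO2 (preparative HPLC if needed)
Reagents that add atoms: methyl chloroformate, COC(=O)Cl
Why: Organocerium 1,2-addition to one of the two homotopic carbonyls, chosen because alkynylcerium reagents add to enolisable ketones without deprotonating them, with the acetylide expected to enter anti to the bromine on the adjacent ring carbon (polar Felkin–Anh control, the transannular bromine lying further from the attack path) so that the carbinol oxygen ends cis to that bromine, and with the alkoxide trapped cold as the carbonate before it can rearrange; only the (3R,4R) half of racemic 5 gives 13, while its (3S,4S) half gives a diastereomeric carbonate (mirror-image ring, same (S) side chain) that is removed in the chromatography, which fixes the absolute configuration of the core.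

Step 7
Reactants: 13 methyl carbonate of the mono-alkynyl carbinol; 9 (R)-tert-butyl(hex-1-yn-3-yloxy)diphenylsilane
Product: 17 trans-bis(methyl carbonate) of the dialkynyl diol (each carbonate oxygen cis to its neighbouring ring bromine), via lithium acetylide 14 (not isolated), via dichlorocerium acetylide 15 (not isolated), via dichlorocerium alkoxide 16 (not isolated)
Conditions: 9, n-BuLi (1.1 equiv), THF, −78 °C; CeCl3 (1.2 equiv), −78 °C; 13, −78 °C; ClCO2Me (1.5 equiv), −78 to 0 °C
Reagents that add atoms: methyl chloroformate, COC(=O)Cl
Why: Second organocerium 1,2-addition; the acetylide should again enter anti to the bromine on the adjacent ring carbon, which is also the face of the neighbouring carbonate oxygen and not of the alkyne, giving the trans-dicarbonate.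

Step 8
Reactants: 17 trans-bis(methyl carbonate) of the dialkynyl diol
Product: 18 dimethyl bis(2,3-allenoate) with both allenes exocyclic to the trans-dibromocyclobutane
Conditions: Pd(OAc)2 (5 mol%), PPh3 (20 mol%), CO (1 atm), MeOH/THF (1:1), 25 °C, stopped at full conversion
Reagents that add atoms: carbon monoxide, [C-]#[O+]; methanol, CO
Why: Tsuji carbonylation of tertiary propargylic carbonates: zerovalent palladium displaces each carbonate in anti-SN2' fashion, CO inserts and methanol gives the 2,3-allenoate, so each ester should end on the ring face opposite the departed oxygen and both allene axes are set from the carbinol centres; the ring bromides of 17 are unactivated secondary bromides, and because each becomes allylic to an allene in 18 (shielded there by the silyl ether and able to ionise only by forming a cyclobutene) the reaction is not prolonged.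

Step 9
Reactants: 18 dimethyl bis(2,3-allenoate)
Product: 19 bis(tert-butyldiphenylsilyl) ether of the tetrabromo bis-spirolactone
Conditions: CuBr2 (5 equiv), acetone/H2O (2:1), 60 °C
Reagents that add atoms: copper dibromide, Br[Cu]Br; water, O
Why: Copper-mediated bromolactonisation of 2,3-allenoates (Ma cyclisation): bromine goes to the central allene carbon while the ester carbonyl oxygen closes on the ring carbon from the face on which the ester lies, so each axis is copied into a spiro centre and both lactone oxygens should end anti to the neighbouring ring bromine and anti to each other.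

Step 10
Reactants: 19 bis(tert-butyldiphenylsilyl) ether of the tetrabromo bis-spirolactone
Product: 20 tetrabromo bis-spirolactone diol ((S)- and (R)-1-hydroxybutyl side chains)
Conditions: HF·pyridine, THF, 0 to 25 °C
Reagents that add atoms: none
Why: Fluoride cleavage of both silyl ethers under weakly acidic, poorly nucleophilic conditions should leave the vinylic and ring bromides and the lactones alone; no stereocentre is involved.

Step 11
Reactants: 20 tetrabromo bis-spirolactone diol
Product: 21 CNP0266230.1
Conditions: Ac2O (3 equiv), Sc(OTf)3 (2 mol%), MeCN, 0 °C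
Reagents that add atoms: acetic anhydride, CC(=O)OC(C)=O
Why: Lewis-acid-catalysed O-acetylation of the two secondary alcohols proceeds with retention and avoids amine nucleophiles that could displace the vinylogous acyl bromides.

**Compound list**

1 | dichlorovinylene carbonate (4,5-dichloro-1,3-dioxol-2-one) | O=C1OC(Cl)=C(Cl)O1 | starting material
2 | acetylene | C#C | starting material
3 | cis-1,5-dichloro-2,4-dioxabicyclo[3.2.0]hept-6-en-3-one (meso) | O=C1O[C@]2(Cl)C=C[C@]2(Cl)O1 | intermediate
4 | trans-6,7-dibromo-cis-1,5-dichloro-2,4-dioxabicyclo[3.2.0]heptan-3-one (racemate; the enantiomer drawn leads on) | O=C1O[C@]2(Cl)[C@@H](Br)[C@H](Br)[C@]2(Cl)O1 | intermediate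
5 | rac-(3R,4R)-3,4-dibromocyclobutane-1,2-dione (the (3R,4R) enantiomer drawn is the one that reaches the target) | O=C1[C@@H](Br)[C@H](Br)C1=O | intermediate
6 | (S)-hex-1-yn-3-ol | CCC[C@H](O)C#C | starting material
7 | (S)-tert-butyl(hex-1-yn-3-yloxy)diphenylsilane | CCC[C@H](O[Si](c3ccccc3)(c4ccccc4)C(C)(C)C)C#C | intermediate
8 | (R)-hex-1-yn-3-ol | C#C[C@@H](CCC)O | starting material
9 | (R)-tert-butyl(hex-1-yn-3-yloxy)diphenylsilane | C#C[C@@H](CCC)O[Si](c3ccccc3)(c4ccccc4)C(C)(C)C | intermediate
10 | lithium acetylide of 7 (not isolated) | CCC[C@H](O[Si](c3ccccc3)(c4ccccc4)C(C)(C)C)C#C[Li] | intermediate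
11 | dichlorocerium acetylide of 7 (not isolated) | CCC[C@H](O[Si](c3ccccc3)(c4ccccc4)C(C)(C)C)C#C[Ce](Cl)Cl | intermediate
12 | dichlorocerium alkoxide of the mono-adduct (not isolated; alkoxide oxygen cis to the neighbouring Br) | CCC[C@H](O[Si](c3ccccc3)(c4ccccc4)C(C)(C)C)C#C[C@]1(O[Ce](Cl)Cl)[C@@H](Br)[C@H](Br)C1=O | intermediate
13 | 3,4-dibromo-2-oxo-1-[(S)-3-(tert-butyldiphenylsilyloxy)hex-1-ynyl]cyclobutyl methyl carbonate (carbonate O cis to the neighbouring Br; ring Br trans) | CCC[C@H](O[Si](c3ccccc3)(c4ccccc4)C(C)(C)C)C#C[C@]1(OC(=O)OC)[C@@H](Br)[C@H](Br)C1=O | intermediate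
14 | lithium acetylide of 9 (not isolated) | [Li]C#C[C@@H](CCC)O[Si](c3ccccc3)(c4ccccc4)C(C)(C)C | intermediate
15 | dichlorocerium acetylide of 9 (not isolated) | Cl[Ce](Cl)C#C[C@@H](CCC)O[Si](c3ccccc3)(c4ccccc4)C(C)(C)C | intermediate
16 | dichlorocerium alkoxide of the bis-adduct (not isolated) | CCC[C@H](O[Si](c3ccccc3)(c4ccccc4)C(C)(C)C)C#C[C@]1(OC(=O)OC)[C@@H](Br)[C@H](Br)[C@@]1(O[Ce](Cl)Cl)C#C[C@@H](CCC)O[Si](c3ccccc3)(c4ccccc4)C(C)(C)C | intermediate
17 | trans-bis(methyl carbonate) of 3,4-dibromo-1,2-dialkynylcyclobutane-1,2-diol (each carbonate O cis to its neighbouring Br; (S) and (R) side chains) | CCC[C@H](O[Si](c3ccccc3)(c4ccccc4)C(C)(C)C)C#C[C@]1(OC(=O)OC)[C@@H](Br)[C@H](Br)[C@@]1(OC(=O)OC)C#C[C@@H](CCC)O[Si](c3ccccc3)(c4ccccc4)C(C)(C)C | intermediate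
18 | dimethyl bis(2,3-allenoate): trans-3,4-dibromocyclobutane-1,2-diylidene bis-allene, each ester on the ring face opposite the former carbonate oxygen | CCC[C@H](O[Si](c3ccccc3)(c4ccccc4)C(C)(C)C)C(C(=O)OC)=[C@]=C1[C@@H](Br)[C@H](Br)C1=[C@]=C(C(=O)OC)[C@@H](CCC)O[Si](c3ccccc3)(c4ccccc4)C(C)(C)C | intermediate
19 | bis(tert-butyldiphenylsilyl) ether of the tetrabromo bis-spirolactone (lactone oxygens trans; each ring Br anti to the neighbouring lactone oxygen) | CCC[C@H](O[Si](c3ccccc3)(c4ccccc4)C(C)(C)C)C1=C(Br)[C@@]2(OC1=O)[C@@H](Br)[C@H](Br)[C@@]21OC(=O)C([C@@H](CCC)O[Si](c3ccccc3)(c4ccccc4)C(C)(C)C)=C1Br | intermediate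
20 | tetrabromo bis-spirolactone diol ((S)- and (R)-1-hydroxybutyl side chains) | CCC[C@H](O)C1=C(Br)[C@@]2(OC1=O)[C@@H](Br)[C@H](Br)[C@@]21OC(=O)C([C@@H](CCC)O)=C1Br | intermediate
21 | CNP0266230.1 | CCC[C@H](OC(C)=O)C1=C(Br)[C@@]2(OC1=O)[C@@H](Br)[C@H](Br)[C@@]21OC(=O)C([C@@H](CCC)OC(C)=O)=C1Br | target

**Step count and risks**

Total steps: 11. Longest linear sequence: 9 (steps 1–3 and 6–11); steps 4 and 5 are side branches.

Most likely to fail:

Step 6. The organometallic may abstract the proton at the CHBr next to the carbonyl, after which bromide is lost (E1cB). Facial selectivity may also erode because the transannular bromine shields the face that the adjacent bromine leaves open. The separation of the two diastereomeric adducts, whose stereocentres are held apart by the alkyne, may be incomplete. The fallback sets out from 3 and returns at 13. Hydrolysis of 3 (H2O, acetone) gives cyclobut-3-ene-1,2-dione F1, which has no sp3 α-hydrogen. Addition of 11 and trapping with ClCO2Me gives the enone carbonate F2 together with its carbinol epimer F3, and the two are separated by chromatography. Br2 in CH2Cl2 then adds anti across the ring alkene of F2. The bromine next to the carbinol carbon is expected to end on the face of the carbonate oxygen and not of the alkyne, which gives 13.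

Step 7. The second addition may show poor facial selectivity (cis- in place of trans-dicarbonate), and ketone 13 can again lose HBr by deprotonation. The fallback sets out from 3, runs through cyclobut-3-ene-1,2-dione F1 and the enone carbonate F2 described above, and returns at 17. Acetylide 15 is added to the enone carbonyl of F2, where no bromine is present and metal coordination to the carbonate should steer delivery to the carbonate face. Trapping with ClCO2Me gives the trans-dicarbonate of the cyclobutene F4. Anti addition of Br2 follows, with bromide opening the bromonium ion at the CH whose neighbouring carbinol carbon turns its oxygen to the attack face, and gives 17.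

Step 9. The axis-to-centre transfer may erode through reversible halocupration of the allene, and the second ring closure may stall because the second spiro centre is crowded. The fallback sets out from 17 and returns at 19. The carbonylation is run in THF/H2O in place of methanol (Pd(OAc)2, PPh3, CO) to give the bis(2,3-allenoic acid) F5. F5 is closed with N-bromosuccinimide and K2CO3 in MeCN at −20 °C, a metal-free bromonium-induced lactonisation of the free acids in which each carboxylate again attacks from the face it occupies.

Further compounds
F1 | step 6 | cyclobut-3-ene-1,2-dione | O=C1C=CC1=O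
F2 | step 6 | 4-oxo-1-[(S)-3-(tert-butyldiphenylsilyloxy)hex-1-ynyl]cyclobut-2-enyl methyl carbonate (carbinol configuration as in 13) | CCC[C@H](O[Si](c3ccccc3)(c4ccccc4)C(C)(C)C)C#C[C@]1(OC(=O)OC)C=CC1=O
F3 | step 6 | carbinol epimer of F2 (removed) | CCC[C@H](O[Si](c3ccccc3)(c4ccccc4)C(C)(C)C)C#C[C@@]1(OC(=O)OC)C=CC1=O
F4 | step 7 | trans-bis(methyl carbonate) of 3,4-dialkynylcyclobut-1-ene-3,4-diol ((S) and (R) side chains) | CCC[C@H](O[Si](c3ccccc3)(c4ccccc4)C(C)(C)C)C#C[C@]1(OC(=O)OC)C=C[C@@]1(OC(=O)OC)C#C[C@@H](CCC)O[Si](c3ccccc3)(c4ccccc4)C(C)(C)C
F5 | step 9 | bis(2,3-allenoic acid) corresponding to 18 | CCC[C@H](O[Si](c3ccccc3)(c4ccccc4)C(C)(C)C)C(C(=O)O)=[C@]=C1[C@@H](Br)[C@H](Br)C1=[C@]=C(C(=O)O)[C@@H](CCC)O[Si](c3ccccc3)(c4ccccc4)C(C)(C)C
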